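## The problem

The target is an open array of four benzene rings with no fused ring. It is a 1,1,3-triarylpropane: one carbon carries ring B (4-hydroxyphenyl) and ring C (a 4,6-dialkylresorcinol), and the far end carries ring A (4-hydroxy-2-methoxyphenyl). The second alkyl position of ring C bears a 3-oxopropyl chain that ends in the ring D aryl ketone. No ring template helps, so every aryl–carbon bond must be made on purpose and ring C must receive four different substituents in a fixed pattern. The only stereocentre is the diarylmethine CH. Its two aryl groups differ only by the oxygens of ring C and there is no second centre to relay from, so it must be set by a reagent-controlled step and then kept away from chemistry that ionises or deprotonates a doubly benzylic position. Ring A and ring C share the same 1-alkyl-2,4-dioxygenated pattern, so an electrophilic substitution meant for ring C is selective only while ring A is absent. The benzylic carbon next to ring A is a CH2 and that next to ring D is a C=O, so the ketone must not be present when the other position is reduced. Five free phenols (two on an easily oxidised resorcinol) and one aryl methyl ether that must stay call for a single protecting group that is removed under neutral conditions at the end. The enabling feature is the ring C oxygen ortho to the stereocentre. If it is removed in thought and its ring carbon is bonded to the second chain carbon, then that ring carbon, the neighbouring ring carbon, the CH, its CH2 and the next chain carbon form the five-membered ring of a 3-aryl-indan-1-one, with the carbonyl on the carbon that needs the oxygen back.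

## Retrosynthesis

**19 to 18.** The five O–benzyl bonds of 18 are cut. Benzyl is chosen for all phenols because one neutral hydrogenolysis frees them together and leaves the methyl ether of ring A alone; silyl or acyl groups would not survive the organometallic and acidic steps. 18 is no simpler in skeleton, but it is free of acidic and oxidisable phenols. The forward reaction must cleave five ethers without reducing the electron-rich ring D ketone.

**18 to 15 and 17 (17 from 16).** The bond between ring C and the first CH2 of the ketone chain is cut. A Heck arylation of the secondary allylic alcohol 17 with the aryl bromide 15 should give the saturated ketone directly. Ring D and its carbonyl therefore arrive last and never see the deoxygenation of the other chain. A Friedel–Crafts alkylation could not tell ring C from ring A, and an aldol route would need a ring C aldehyde that cannot pass the Grignard step. 17 is one step from the aldehyde 16. The forward reaction must insert zerovalent palladium into an electron-rich, ortho-substituted C–Br bond and then eliminate hydride towards the carbinol carbon.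

**15 to 14, then to 10 and 13 (13 from 12, 12 from 11).** The CH2 next to ring A is taken back to a ketone, and the bond between that carbon and ring A is cut. The carbon is the acyl carbon of the Weinreb amide 10, so the former indanone carbonyl carbon stays in the skeleton. The aryl Grignard reagent 13 comes from the bromide 12, the benzyl ether of the phenol 11. Ring A must enter after ring C has been brominated, since the two rings are equally nucleophilic. The ketone 14 is easy to deoxygenate because its aryl group carries ortho and para oxygens. The forward steps need single addition to the amide and a reduction that leaves the aryl bromide and benzyl ethers alone.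

**10 to 9, 8 and 7.** The C–Br bond is cut first, then one O–benzyl bond, then the amide C–N bond, which closes back to the lactone 7. In 9 the free position of ring C that is para to one benzyloxy group and ortho to the other is the most nucleophilic carbon of the molecule; ring B has only one oxygen. Opening 7 with an aluminium amide gives the Weinreb amide and the free phenol 8 in one operation. This is shorter than going through an ester. 7 is bicyclic, compact and carries the stereocentre.

**7 to 6.** The aryl C–O bond of the lactone is cut, which removes the oxygen and leaves the indanone 6. The forward step is a Baeyer–Villiger oxidation with aryl migration, a known conversion of 3-aryl-indan-1-ones into 4-aryl-dihydrocoumarins. It places the oxygen on exactly the ring carbon that held the carbonyl. The stereocentre is beta to the carbonyl and is not touched. The forward reaction needs aryl migration to beat migration of the CH2 group.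

**6 to 5.** The acyl–CH2 bond and the C–H bond at the stereocentre are cut. 5 is achiral, has one ring fewer and no stereocentre. The stereochemical problem becomes the choice of one face of a 1,1-diarylethene by a chiral bisphosphine on rhodium. A Friedel–Crafts closure of a diarylpropanoic acid would need the stereocentre beforehand, and a conjugate addition to an indenone would need an unstable acceptor. The forward reaction must give high enantioface selection and must outrun decarbonylation.

**5 to 3 and 4 (3 from 1).** The aryl–vinyl bond is cut. A Suzuki coupling joins the enol triflate 3, made from the methyl ketone 1, with the formyl boronic acid 4. Both partners carry their benzyl ethers from purchase, so the key-step substrate is reached in two steps. The forward steps need a mild base so that the triflate is not hydrolysed and the boronic acid is not protodeboronated.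

## Roads not taken

**Alternative 1:** The cut removes four carbon–carbon bonds of ring C and builds the resorcinol from two acyclic partners. These are the alpha-diazo enone A2, (3E,7R)-9-[4-(benzyloxy)-2-methoxyphenyl]-7-[4-(benzyloxy)phenyl]-1-{2-[4-(benzyloxy)phenyl]-1,3-dioxolan-2-yl}-6-diazonon-3-en-5-one, and the silyl ynol ether A3, (triisopropylsiloxy)ethyne. Irradiation of A2 would cause a Wolff rearrangement to a vinylketene. A3 would add by (2+2) cycloaddition, the cyclobutenone would open in a four-electron step, and the dienylketene would close in a six-electron step to give the phenol A1 (Danheiser benzannulation).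

- Merits: every substituent of ring C is placed by connectivity and not by electrophilic substitution, and the two ring C oxygens emerge differentiated.
- Weak points: the step makes no stereocentre. The diarylmethine must already be in A2, on the carbon next to the diazo carbon, where a 1,2-hydride shift of the tertiary benzylic hydrogen to the carbene centre competes with the Wolff rearrangement and would erase it. A2 already holds ring A, ring B and the masked ring D ketone and needs its own asymmetric step and a deacylative diazo transfer. The photochemical step is run on late material.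
- Comparison: in regiocontrol of ring C this road is better than the chosen plan, which relies on the directing power of two benzyloxy groups in step 7 and on the late entry of ring A. The chosen plan sets against this a catalytic key step that creates the stereocentre on a two-step substrate, and a clearly lower step count.

**Alternative 2:** The cut is the aryl C–O bond of the lactone, to be made by C–H functionalisation. The achiral acid A4, 3,3-bis[4-(benzyloxy)phenyl]propanoic acid, has two enantiotopic aryl groups. It would be closed to the lactone A5, (4R)-7-(benzyloxy)-4-[4-(benzyloxy)phenyl]-3,4-dihydro-2H-chromen-2-one, which is the same compound as 7. Pd(OAc)2 with a chiral mono-N-protected amino acid would cleave one ortho C–H bond under carboxylate direction. PhI(OAc)2 would oxidise the palladacycle to tetravalent palladium, and C–O reductive elimination would close the ring.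

- Merits: A4 is symmetrical and easily made, no prefunctionalised arene is needed, and the route joins the chosen one at 7. It would reach 7 in the same number of steps or one fewer.
- Weak points: enantioselective C–H lactonisation of this kind is established for diarylacetic acids, which close a five-membered lactone through a six-membered palladacycle. A4 is one carbon longer, so it needs a seven-membered palladacycle and places the prochiral carbon further from the metal. Reactivity and ligand control are both extrapolations. The electron-rich benzyloxyarenes are also exposed to a hypervalent iodine oxidant.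
- Comparison: in step count and atom economy this road is equal or slightly better. The chosen plan sets against this an enantio-determining step from a demonstrated reaction class, in which the alkene is bound to the metal next to the chiral ligand, and a key step that uses no oxidant.

**Alternative 3:** The cut removes the CH–CH2 bond and the O–C bond of a chroman. The partners are the ortho-hydroxybenzhydrol A6, methyl 3-[2-(benzyloxy)-5-{[4-(benzyloxy)phenyl](hydroxy)methyl}-4-hydroxyphenyl]propanoate, and the enamide A7, N-{1-[4-(benzyloxy)-2-methoxyphenyl]ethenyl}acetamide. A chiral BINOL-derived phosphoric acid would dehydrate A6 to a hydrogen-bonded ortho-quinone methide. The CH2 terminus of A7 would add to the methide carbon, and the phenol oxygen would capture the acyliminium ion to give the 2-amidochroman A8, methyl 3-{(2S,4R)-2-acetamido-7-(benzyloxy)-2-[4-(benzyloxy)-2-methoxyphenyl]-4-[4-(benzyloxy)phenyl]-3,4-dihydro-2H-chromen-6-yl}propanoate. The aminal centre would be removed later.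

- Merits: it is the most convergent road. Ring A, the CH–CH2 bond and the stereocentre arrive in one metal-free step, and ring C already carries its chain.
- Weak points: A6 needs the two ring C oxygens told apart in the less accessible sense (free hydroxyl para to the chain, benzyl ether ortho to it). The quinone methide is stabilised by a para benzyloxy group and by the 4-benzyloxyphenyl group, so it has strong benzhydryl cation character; a loose ion pair and an uncatalysed background addition threaten the enantioselectivity. A7 is hindered by its ortho methoxy group. After the key step the aminal must be hydrolysed, the phenol protected, the ketone deoxygenated and the ester turned into the ring D ketone, so the total is not lower.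
- Comparison: this road is more convergent and avoids both the Baeyer–Villiger step and the late Heck coupling. The chosen plan sets against this an enantiocontrol that is fixed at a metal centre and does not depend on ion pairing, a key-step substrate available in two steps, and no need to differentiate the ring C oxygens.

Key step: step 3

Assumption: (R)-BINAP is written as the ligand antipode that leads to the (3R)-indanone 6; if the sense of induction on this substrate is the opposite, (S)-BINAP is used and nothing else changes.
Assumption: compounds 1, 4, 11 and 16 are taken as catalogue materials that are bought with their benzyl ether or free phenol as drawn.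

## Route

Step 1
Reactants: 1 1-[4-(benzyloxy)phenyl]ethan-1-one
Product: 3 1-[4-(benzyloxy)phenyl]ethenyl trifluoromethanesulfonate, via potassium enolate 2 (not isolated)
Conditions: KN(SiMe3)2, THF, −78 °C; then PhNTf2, −78 to 0 °C
Reagents that add atoms: N-phenylbis(trifluoromethanesulfonimide), O=S(=O)(N(c1ccccc1)S(=O)(=O)C(F)(F)F)C(F)(F)F
Why: Enol triflate formation; the methyl ketone has one enolisable side, and its potassium enolate is sulfonylated on oxygen by the N-aryl triflimide.

Step 2
Reactants: 3 1-[4-(benzyloxy)phenyl]ethenyl trifluoromethanesulfonate; 4 [4-(benzyloxy)-2-formylphenyl]boronic acid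
Product: 5 5-(benzyloxy)-2-{1-[4-(benzyloxy)phenyl]ethenyl}benzaldehyde
Conditions: Pd(PPh3)4 (5 mol%), K3PO4, 1,4-dioxane/H2O, 60 °C
Reagents that add atoms: none
Why: Suzuki–Miyaura coupling of a vinyl triflate with an arylboronic acid; zerovalent palladium inserts into the C–OTf bond, and transmetalation and reductive elimination give the 1,1-diarylethene. The aldehyde and benzyl ethers are inert, and the mild base and temperature limit triflate hydrolysis and protodeboronation.

Step 3
Reactants: 5 5-(benzyloxy)-2-{1-[4-(benzyloxy)phenyl]ethenyl}benzaldehyde
Product: 6 (3R)-6-(benzyloxy)-3-[4-(benzyloxy)phenyl]-2,3-dihydro-1H-inden-1-one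
Conditions: [Rh((R)-BINAP)]BF4 (3 mol%; from [Rh(nbd)2]BF4 and (R)-BINAP, H2 then argon; nbd = norbornadiene), CH2Cl2, rt
Reagents that add atoms: none
Why: Oxidative addition of the aldehyde C–H bond to the cationic monovalent rhodium centre gives an acyl hydride of trivalent rhodium; the ortho 1,1-diarylethene then inserts into the Rh–H bond so that hydrogen goes to the diaryl carbon and rhodium to the CH2 carbon, and C–C reductive elimination from the six-membered acyl rhodacycle releases the ketone and monovalent rhodium. The closest known reaction type is the rhodium–BINAP-catalysed enantioselective intramolecular hydroacylation of 2-(1-substituted vinyl)benzaldehydes, 1-aryl members included, to 3-substituted indan-1-ones. The one ring formed is the five-membered ketone, closed formally in a 5-endo-trig sense because both alkene carbons end up in the ring, but reached by reductive elimination from the metallacycle, so the geometric limits of a direct endo attack do not apply. The new stereocentre at C3 is created in the hydride insertion, and its configuration is decided by which enantioface of the alkene can bind in the chiral pocket of the C2-symmetric bisphosphine, which is the only source of chirality. Regiochemistry is secured by the tether, because hydride delivery to the CH2 terminus would lead to a five-membered rhodacycle and a benzocyclobutenone, which is not a viable outlet. Chemoselectivity against decarbonylation is needed and is secured by the ortho position of the alkene, which makes insertion intramolecular and fast, and by the weakly coordinating BF4 counter-ion, which keeps coordination sites free. The alkene has no allylic hydrogen, so double-bond migration cannot divert the substrate, and the benzyl ethers are spectators.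

Step 4
Reactants: 6 (3R)-6-(benzyloxy)-3-[4-(benzyloxy)phenyl]-2,3-dihydro-1H-inden-1-one
Product: 7 (4R)-7-(benzyloxy)-4-[4-(benzyloxy)phenyl]-3,4-dihydro-2H-chromen-2-one
Conditions: mCPBA, TsOH·H2O (cat.), CH2Cl2, 0 °C to rt
Reagents that add atoms: 3-chloroperoxybenzoic acid, O=C(OO)c1cccc(Cl)c1
Why: Baeyer–Villiger oxidation; in the acid-catalysed peracid adduct the aryl carbon migrates in preference to the primary CH2, as is known for 3-aryl-indan-1-ones, which give 4-aryl-dihydrocoumarins. The stereocentre is beta to the carbonyl, is not enolisable and takes no part, so the configuration is kept.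

Step 5
Reactants: 7 (4R)-7-(benzyloxy)-4-[4-(benzyloxy)phenyl]-3,4-dihydro-2H-chromen-2-one
Product: 8 (3R)-3-[4-(benzyloxy)-2-hydroxyphenyl]-3-[4-(benzyloxy)phenyl]-N-methoxy-N-methylpropanamide
Conditions: MeNH(OMe)·HCl, AlMe3, CH2Cl2, 0 °C to rt; cold 1 M HCl work-up
Reagents that add atoms: N,O-dimethylhydroxylamine hydrochloride, CNOC.Cl
Why: Aminolysis of a lactone with an aluminium amide (Weinreb amide formation); the aryl ester is an activated acyl donor, and the conditions are not basic enough to affect the stereocentre.

Step 6
Reactants: 8 (3R)-3-[4-(benzyloxy)-2-hydroxyphenyl]-3-[4-(benzyloxy)phenyl]-N-methoxy-N-methylpropanamide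
Product: 9 (3R)-3-[2,4-bis(benzyloxy)phenyl]-3-[4-(benzyloxy)phenyl]-N-methoxy-N-methylpropanamide
Conditions: BnBr, K2CO3, DMF, rt
Reagents that add atoms: benzyl bromide, BrCc1ccccc1
Why: Williamson ether synthesis on the phenol; the Weinreb amide is stable to carbonate, and capping the phenol prevents relactonisation and turns ring C into a defined resorcinol diether for the next step.

Step 7
Reactants: 9 (3R)-3-[2,4-bis(benzyloxy)phenyl]-3-[4-(benzyloxy)phenyl]-N-methoxy-N-methylpropanamide
Product: 10 (3R)-3-[2,4-bis(benzyloxy)-5-bromophenyl]-3-[4-(benzyloxy)phenyl]-N-methoxy-N-methylpropanamide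
Conditions: NBS (1.0 equiv), MeCN, 0 °C
Reagents that add atoms: N-bromosuccinimide, O=C1CCC(=O)N1Br
Why: Electrophilic aromatic bromination; C5 of ring C is para to one benzyloxy group and ortho to the other, so it is far more nucleophilic than any position of the mono-oxygenated ring B. The position between the two ethers is sterically shielded, and ring A is not yet present.

Step 8
Reactants: 11 4-bromo-3-methoxyphenol
Product: 12 4-(benzyloxy)-1-bromo-2-methoxybenzene
Conditions: BnBr, K2CO3, acetone, reflux
Reagents that add atoms: benzyl bromide, BrCc1ccccc1
Why: Williamson ether synthesis; the phenol is the only nucleophilic site, and the aryl bromide is inert to carbonate.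

Step 9
Reactants: 12 4-(benzyloxy)-1-bromo-2-methoxybenzene; 10 (3R)-3-[2,4-bis(benzyloxy)-5-bromophenyl]-3-[4-(benzyloxy)phenyl]-N-methoxy-N-methylpropanamide
Product: 14 (3R)-1-[4-(benzyloxy)-2-methoxyphenyl]-3-[2,4-bis(benzyloxy)-5-bromophenyl]-3-[4-(benzyloxy)phenyl]propan-1-one, via aryl Grignard reagent 13 (not isolated)
Conditions: 12, Mg, I2 (cat.), THF, reflux; then 10, THF, 0 °C to rt; aqueous work-up
Reagents that add atoms: none
Why: Weinreb ketone synthesis; the aryl Grignard reagent adds once because the chelated tetrahedral adduct lasts until work-up. An aryl bromide does not exchange with an aryl Grignard reagent at this temperature, so the bromide of ring C is kept.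

Step 10
Reactants: 14 (3R)-1-[4-(benzyloxy)-2-methoxyphenyl]-3-[2,4-bis(benzyloxy)-5-bromophenyl]-3-[4-(benzyloxy)phenyl]propan-1-one
Product: 15 1,5-bis(benzyloxy)-2-bromo-4-{(1R)-3-[4-(benzyloxy)-2-methoxyphenyl]-1-[4-(benzyloxy)phenyl]propyl}benzene
Conditions: Et3SiH, CF3CO2H, CH2Cl2, 0 °C to rt
Reagents that add atoms: none
Why: Ionic hydrogenation of an electron-rich aryl ketone; hydride transfer to the protonated ketone, ionisation of the benzylic alcohol to a cation stabilised by the ortho methoxy and para benzyloxy groups of ring A, and a second hydride transfer give the CH2 group. The aryl bromide is inert and the stereocentre carries no ionisable group.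

Step 11
Reactants: 16 4-(benzyloxy)benzaldehyde
Product: 17 1-[4-(benzyloxy)phenyl]prop-2-en-1-ol (racemic)
Conditions: CH2=CHMgBr, THF, 0 °C
Reagents that add atoms: vinylmagnesium bromide, C=C[Mg]Br
Why: Grignard 1,2-addition to an aldehyde; the alcohol is racemic, which does not matter because its carbinol carbon becomes the ketone carbon in step 12.

Step 12
Reactants: 15 1,5-bis(benzyloxy)-2-bromo-4-{(1R)-3-[4-(benzyloxy)-2-methoxyphenyl]-1-[4-(benzyloxy)phenyl]propyl}benzene; 17 1-[4-(benzyloxy)phenyl]prop-2-en-1-ol
Product: 18 3-{2,4-bis(benzyloxy)-5-[(1R)-3-[4-(benzyloxy)-2-methoxyphenyl]-1-[4-(benzyloxy)phenyl]propyl]phenyl}-1-[4-(benzyloxy)phenyl]propan-1-one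
Conditions: Pd(OAc)2 (5 mol%), P(o-tol)3 (10 mol%), NaHCO3, DMF, 100 °C
Reagents that add atoms: none
Why: Mizoroki–Heck arylation of a secondary allylic alcohol; the aryl palladium species adds to the terminal alkene carbon, and beta-hydride elimination towards the carbinol carbon gives an enol that tautomerises to the saturated ketone. Ring D and its carbonyl group thus arrive in one step, after the deoxygenation is over.

Step 13
Reactants: 18 3-{2,4-bis(benzyloxy)-5-[(1R)-3-[4-(benzyloxy)-2-methoxyphenyl]-1-[4-(benzyloxy)phenyl]propyl]phenyl}-1-[4-(benzyloxy)phenyl]propan-1-one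
Product: 19 3-{2,4-dihydroxy-5-[(1R)-3-(4-hydroxy-2-methoxyphenyl)-1-(4-hydroxyphenyl)propyl]phenyl}-1-(4-hydroxyphenyl)propan-1-one
Conditions: H2 (1 atm), 10% Pd/C, EtOAc/MeOH, rt
Reagents that add atoms: none
Why: Catalytic hydrogenolysis of five aryl benzyl ethers; the electron-rich 4-oxyphenyl ketone and the aryl methyl ether should be inert at balloon pressure and room temperature. The stereocentre has no bond that can be cleaved under these conditions.

## Compound list

1 | 1-[4-(benzyloxy)phenyl]ethan-1-one | CC(=O)c1ccc(OCc2ccccc2)cc1 | starting material
2 | potassium 1-[4-(benzyloxy)phenyl]ethen-1-olate | [K+].C=C([O-])c1ccc(OCc2ccccc2)cc1 | intermediate (not isolated)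
3 | 1-[4-(benzyloxy)phenyl]ethenyl trifluoromethanesulfonate | C=C(OS(=O)(=O)C(F)(F)F)c1ccc(OCc2ccccc2)cc1 | intermediate
4 | [4-(benzyloxy)-2-formylphenyl]boronic acid | O=Cc1cc(OCc2ccccc2)ccc1B(O)O | starting material
5 | 5-(benzyloxy)-2-{1-[4-(benzyloxy)phenyl]ethenyl}benzaldehyde | O=Cc1cc(OCc2ccccc2)ccc1C(=C)c1ccc(OCc2ccccc2)cc1 | intermediate
6 | (3R)-6-(benzyloxy)-3-[4-(benzyloxy)phenyl]-2,3-dihydro-1H-inden-1-one | O=C1C[C@H](c2ccc(OCc3ccccc3)cc2)c2ccc(OCc3ccccc3)cc21 | intermediate
7 | (4R)-7-(benzyloxy)-4-[4-(benzyloxy)phenyl]-3,4-dihydro-2H-chromen-2-one | O=C1C[C@H](c2ccc(OCc3ccccc3)cc2)c2ccc(OCc3ccccc3)cc2O1 | intermediate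
8 | (3R)-3-[4-(benzyloxy)-2-hydroxyphenyl]-3-[4-(benzyloxy)phenyl]-N-methoxy-N-methylpropanamide | CON(C)C(=O)C[C@H](c1ccc(OCc2ccccc2)cc1)c1ccc(OCc2ccccc2)cc1O | intermediate
9 | (3R)-3-[2,4-bis(benzyloxy)phenyl]-3-[4-(benzyloxy)phenyl]-N-methoxy-N-methylpropanamide | CON(C)C(=O)C[C@H](c1ccc(OCc2ccccc2)cc1)c1ccc(OCc2ccccc2)cc1OCc1ccccc1 | intermediate
10 | (3R)-3-[2,4-bis(benzyloxy)-5-bromophenyl]-3-[4-(benzyloxy)phenyl]-N-methoxy-N-methylpropanamide | CON(C)C(=O)C[C@H](c1ccc(OCc2ccccc2)cc1)c1cc(Br)c(OCc2ccccc2)cc1OCc1ccccc1 | intermediate
11 | 4-bromo-3-methoxyphenol | COc1cc(O)ccc1Br | starting material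
12 | 4-(benzyloxy)-1-bromo-2-methoxybenzene | COc1cc(OCc2ccccc2)ccc1Br | intermediate
13 | [4-(benzyloxy)-2-methoxyphenyl]magnesium bromide | COc1cc(OCc2ccccc2)ccc1[Mg]Br | intermediate (not isolated)
14 | (3R)-1-[4-(benzyloxy)-2-methoxyphenyl]-3-[2,4-bis(benzyloxy)-5-bromophenyl]-3-[4-(benzyloxy)phenyl]propan-1-one | COc1cc(OCc2ccccc2)ccc1C(=O)C[C@H](c1ccc(OCc2ccccc2)cc1)c1cc(Br)c(OCc2ccccc2)cc1OCc1ccccc1 | intermediate
15 | 1,5-bis(benzyloxy)-2-bromo-4-{(1R)-3-[4-(benzyloxy)-2-methoxyphenyl]-1-[4-(benzyloxy)phenyl]propyl}benzene | COc1cc(OCc2ccccc2)ccc1CC[C@H](c1ccc(OCc2ccccc2)cc1)c1cc(Br)c(OCc2ccccc2)cc1OCc1ccccc1 | intermediate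
16 | 4-(benzyloxy)benzaldehyde | O=Cc1ccc(OCc2ccccc2)cc1 | starting material
17 | 1-[4-(benzyloxy)phenyl]prop-2-en-1-ol (racemic) | C=CC(O)c1ccc(OCc2ccccc2)cc1 | intermediate
18 | 3-{2,4-bis(benzyloxy)-5-[(1R)-3-[4-(benzyloxy)-2-methoxyphenyl]-1-[4-(benzyloxy)phenyl]propyl]phenyl}-1-[4-(benzyloxy)phenyl]propan-1-one | COc1cc(OCc2ccccc2)ccc1CC[C@H](c1ccc(OCc2ccccc2)cc1)c1cc(CCC(=O)c2ccc(OCc3ccccc3)cc2)c(OCc2ccccc2)cc1OCc1ccccc1 | intermediate
19 | 3-{2,4-dihydroxy-5-[(1R)-3-(4-hydroxy-2-methoxyphenyl)-1-(4-hydroxyphenyl)propyl]phenyl}-1-(4-hydroxyphenyl)propan-1-one | COc1cc(O)ccc1CC[C@H](c1ccc(O)cc1)c1cc(CCC(=O)c2ccc(O)cc2)c(O)cc1O | target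

## Step count and least certain steps

Total step count: 13. Longest linear sequence: 11 steps (steps 1 to 7, 9, 10, 12 and 13); steps 8 and 11 make the two side fragments.

**Step 3 (key step).** The most likely failure is insufficient discrimination between the two faces of the alkene, because both of its substituents are aryl groups. Decarbonylation of the acyl rhodium hydride may also compete and tie up the catalyst as a rhodium carbonyl, since the electron-rich 1,1-diarylethene binds less strongly than a simple alkene. The fallback sets out from 16 and comes back at 9. A Horner–Wadsworth–Emmons reaction of 16 with diethyl {2-[methoxy(methyl)amino]-2-oxoethyl}phosphonate (NaH, THF) would give (2E)-3-[4-(benzyloxy)phenyl]-N-methoxy-N-methylprop-2-enamide F1. A rhodium-catalysed asymmetric 1,4-addition of 2,4-bis(benzyloxy)phenylboronic acid to F1 (Rh(acac)(C2H4)2, the BINAP antipode that gives the R centre, 1,4-dioxane/H2O, 100 °C) would then give 9. This is a known reaction class for unsaturated esters and amides. It is demanding here, because the boronic acid is ortho-substituted and the acceptor is electron-rich.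

**Step 12.** The most likely failure is slow oxidative addition into the electron-rich aryl bromide flanked by a benzyloxy group. That leaves room for palladium-hydride isomerisation of 17 to the propiophenone, for beta-hydride elimination away from the carbinol carbon, and for intramolecular arylation of the neighbouring benzyl ether. The fallback sets out from 15 and comes back at 19. Bromine–lithium exchange (n-BuLi, THF, −78 °C) and formylation with DMF would give 2,4-bis(benzyloxy)-5-{(1R)-3-[4-(benzyloxy)-2-methoxyphenyl]-1-[4-(benzyloxy)phenyl]propyl}benzaldehyde F2. A Claisen–Schmidt condensation of F2 with 1 (KOH, EtOH/THF, rt) would give (2E)-3-{2,4-bis(benzyloxy)-5-[(1R)-3-[4-(benzyloxy)-2-methoxyphenyl]-1-[4-(benzyloxy)phenyl]propyl]phenyl}-1-[4-(benzyloxy)phenyl]prop-2-en-1-one F3. Under the conditions of step 13 the C=C bond of F3 is saturated while the benzyl ethers are cleaved, which gives 19 without any palladium coupling.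

**Step 10.** The most likely failure is capture of the benzylic cation before the second hydride transfer. It could cyclise onto ring B or ring C in a Friedel–Crafts sense to an indane, or lose the para benzyl group of ring A through a quinone methide; slow cleavage of benzyl ethers by the acid is also possible. The fallback sets out from 14 and comes back at 15. Condensation with 4-methylbenzenesulfonohydrazide (EtOH, reflux) would give N'-[(3R)-1-[4-(benzyloxy)-2-methoxyphenyl]-3-[2,4-bis(benzyloxy)-5-bromophenyl]-3-[4-(benzyloxy)phenyl]propylidene]-4-methylbenzenesulfonohydrazide F4. Reduction of F4 with catecholborane (CHCl3, 0 °C), then NaOAc·3H2O at reflux, would give 15 through a diazene. No cation is formed on this path.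

**Step 13.** The most likely failure is over-reduction of the ring D aryl ketone to the benzylic alcohol or to the CH2 group once the benzyl ethers are gone, because the catalyst and hydrogen must stay long enough to cleave five ethers. The fallback sets out from 18 and comes back at 19. The benzyl ethers would be cleaved without hydrogen by BCl3 with pentamethylbenzene as cation scavenger (CH2Cl2, −78 °C), conditions that leave the aryl methyl ether and the ketone alone at this temperature. This fallback makes no new compound (F0).

## Further compounds

F1 | step 3 | (2E)-3-[4-(benzyloxy)phenyl]-N-methoxy-N-methylprop-2-enamide | CON(C)C(=O)/C=C/c1ccc(OCc2ccccc2)cc1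
F2 | step 12 | 2,4-bis(benzyloxy)-5-{(1R)-3-[4-(benzyloxy)-2-methoxyphenyl]-1-[4-(benzyloxy)phenyl]propyl}benzaldehyde | COc1cc(OCc2ccccc2)ccc1CC[C@H](c1ccc(OCc2ccccc2)cc1)c1cc(C=O)c(OCc2ccccc2)cc1OCc1ccccc1
F3 | step 12 | (2E)-3-{2,4-bis(benzyloxy)-5-[(1R)-3-[4-(benzyloxy)-2-methoxyphenyl]-1-[4-(benzyloxy)phenyl]propyl]phenyl}-1-[4-(benzyloxy)phenyl]prop-2-en-1-one | COc1cc(OCc2ccccc2)ccc1CC[C@H](c1ccc(OCc2ccccc2)cc1)c1cc(/C=C/C(=O)c2ccc(OCc3ccccc3)cc2)c(OCc2ccccc2)cc1OCc1ccccc1
F4 | step 10 | N'-[(3R)-1-[4-(benzyloxy)-2-methoxyphenyl]-3-[2,4-bis(benzyloxy)-5-bromophenyl]-3-[4-(benzyloxy)phenyl]propylidene]-4-methylbenzenesulfonohydrazide | COc1cc(OCc2ccccc2)ccc1C(=NNS(=O)(=O)c1ccc(C)cc1)C[C@H](c1ccc(OCc2ccccc2)cc1)c1cc(Br)c(OCc2ccccc2)cc1OCc1ccccc1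
F0 | step 13 | none | none
A1 | alternative 1 | 4-{(1R)-3-[4-(benzyloxy)-2-methoxyphenyl]-1-[4-(benzyloxy)phenyl]propyl}-6-(2-{2-[4-(benzyloxy)phenyl]-1,3-dioxolan-2-yl}ethyl)-3-{[tri(propan-2-yl)silyl]oxy}phenol | COc1cc(OCc2ccccc2)ccc1CC[C@H](c1ccc(OCc2ccccc2)cc1)c1cc(CCC2(c3ccc(OCc4ccccc4)cc3)OCCO2)c(O)cc1O[Si](C(C)C)(C(C)C)C(C)C
A2 | alternative 1 | (3E,7R)-9-[4-(benzyloxy)-2-methoxyphenyl]-7-[4-(benzyloxy)phenyl]-1-{2-[4-(benzyloxy)phenyl]-1,3-dioxolan-2-yl}-6-diazonon-3-en-5-one | COc1cc(OCc2ccccc2)ccc1CC[C@H](c1ccc(OCc2ccccc2)cc1)C(=[N+]=[N-])C(=O)/C=C/CCC1(c2ccc(OCc3ccccc3)cc2)OCCO1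
A3 | alternative 1 | (triisopropylsiloxy)ethyne | C#CO[Si](C(C)C)(C(C)C)C(C)C
A4 | alternative 2 | 3,3-bis[4-(benzyloxy)phenyl]propanoic acid | O=C(O)CC(c1ccc(OCc2ccccc2)cc1)c1ccc(OCc2ccccc2)cc1
A5 | alternative 2 | (4R)-7-(benzyloxy)-4-[4-(benzyloxy)phenyl]-3,4-dihydro-2H-chromen-2-one | O=C1C[C@H](c2ccc(OCc3ccccc3)cc2)c2ccc(OCc3ccccc3)cc2O1
A6 | alternative 3 | methyl 3-[2-(benzyloxy)-5-{[4-(benzyloxy)phenyl](hydroxy)methyl}-4-hydroxyphenyl]propanoate | COC(=O)CCc1cc(C(O)c2ccc(OCc3ccccc3)cc2)c(O)cc1OCc1ccccc1
A7 | alternative 3 | N-{1-[4-(benzyloxy)-2-methoxyphenyl]ethenyl}acetamide | C=C(NC(C)=O)c1ccc(OCc2ccccc2)cc1OC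
A8 | alternative 3 | methyl 3-{(2S,4R)-2-acetamido-7-(benzyloxy)-2-[4-(benzyloxy)-2-methoxyphenyl]-4-[4-(benzyloxy)phenyl]-3,4-dihydro-2H-chromen-6-yl}propanoate | CC(=O)N[C@@]1(c2ccc(OCc3ccccc3)cc2OC)C[C@H](c2ccc(OCc3ccccc3)cc2)c2cc(CCC(=O)OC)c(OCc3ccccc3)cc2O1
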